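**Plan**

1. Retrosynthetic cuts, in order: the two B-ring pivalate esters, C5–O (C–H hydroxylation), O1–C8a (oxidative ring closure), C2–C3 (C-acylation), C4–C4a (aryl–acyl bond).
2. Rings A and B are bought: ring A as a syringyl bromide, ring B as 4-O-methylgallic acid. C3, C4 and the 3-OMe come from a methoxyacetyl unit.
3. Forward: aryllithium + Weinreb amide gives the ω-methoxy ketone, C-acylation gives the open 2-methoxy-1,3-diketone, ring C is closed through O1–C8a, then C5–OH is installed and the pivalates are removed.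
4. Enabling feature: C7–OH sits between C6–OMe and C8–OMe and is para to C4a, which carries the C4 carbonyl, so ring A is a 4-acylsyringol that is C2-symmetric about the C7···C4a axis. Its oxidation in methanol gives a masked o-benzoquinone whose electrophilic ring carbons are C8a and C5, and attack of the enol oxygen at either ortho carbon gives the same flavone.
5. The last A-ring C–H (C5) is peri to the C4 carbonyl and is hydroxylated under carbonyl direction.
6. Stereochemistry: the target is achiral, so nothing has to be set.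

Key step: step 7

Remark: the target has no stereocentre and no stereogenic axis, so the given structure is its only stereoisomer. The centres at C2 of diketones 11 and 12 and at C8a of 14 are racemic and are lost on the way to 15.

**Route**

Step 1
Reactants: 1 4-bromo-2,6-dimethoxyphenol
Product: 2 2-(benzyloxy)-5-bromo-1,3-dimethoxybenzene
Conditions: BnBr (1.1 equiv), K2CO3 (1.5 equiv), DMF, 60 °C
Reagents that add atoms: benzyl bromide, BrCc1ccccc1
Why: Williamson O-benzylation of the phenoxide should proceed cleanly, and the benzyl ether survives the aryllithium step and is later removed by hydrogenolysis without touching pivalates.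

Step 2
Reactants: 2 2-(benzyloxy)-5-bromo-1,3-dimethoxybenzene; 3 N,2-dimethoxy-N-methylacetamide
Product: 6 1-[4-(benzyloxy)-3,5-dimethoxyphenyl]-2-methoxyethan-1-one, via aryllithium 4 (not isolated), via tetrahedral lithium adduct 5 (not isolated)
Conditions: n-BuLi (1.05 equiv), THF, −78 °C; then 3 (1.2 equiv), −78 → 0 °C; aq. NH4Cl
Reagents that add atoms: none
Why: Br/Li exchange followed by Weinreb ketone synthesis should give the ω-methoxy ketone, because the chelated adduct 5 resists over-addition and collapses to the ketone only on aqueous work-up.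

Step 3
Reactants: 7 3,5-dihydroxy-4-methoxybenzoic acid
Product: 9 4-methoxy-3,5-bis(pivaloyloxy)benzoic acid, via mixed pivalic anhydride 8 (not isolated)
Conditions: PivCl (3.3 equiv), pyridine, DMAP (cat.), CH2Cl2, 0 °C → rt; then THF/H2O, NaHCO3, rt; 1 M HCl
Reagents that add atoms: pivaloyl chloride, CC(C)(C)C(Cl)=O; water, O
Why: DMAP-catalysed O-acylation should cap both phenols and convert the acid into mixed anhydride 8, which water cleaves at its unhindered aroyl carbonyl while the hindered aryl pivalates remain.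

Step 4
Reactants: 9 4-methoxy-3,5-bis(pivaloyloxy)benzoic acid
Product: 10 4-methoxy-3,5-bis(pivaloyloxy)benzoyl chloride
Conditions: (COCl)2 (1.5 equiv), DMF (cat.), CH2Cl2, 0 °C → rt; concentrated and used crude
Reagents that add atoms: oxalyl chloride, O=C(Cl)C(Cl)=O
Why: Vilsmeier-catalysed acid chloride formation under neutral conditions should leave the aryl pivalates intact.

Step 5
Reactants: 6 1-[4-(benzyloxy)-3,5-dimethoxyphenyl]-2-methoxyethan-1-one; 10 4-methoxy-3,5-bis(pivaloyloxy)benzoyl chloride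
Product: 11 1-[4-(benzyloxy)-3,5-dimethoxyphenyl]-2-methoxy-3-[4-methoxy-3,5-bis(pivaloyloxy)phenyl]propane-1,3-dione
Conditions: MgBr2·OEt2 (2.5 equiv), i-Pr2NEt (3 equiv), CH2Cl2, 0 °C → rt; 10 (1.1 equiv); 1 M HCl work-up
Reagents that add atoms: none
Why: soft-enolisation C-acylation of the ketone, via a magnesium enolate chelated by the α-methoxy group, should form the C2–C3 bond and give the 1,3-diketone directly while tolerating the aryl esters; the new centre is racemic and enolisable and disappears in step 7.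

Step 6
Reactants: 11 1-[4-(benzyloxy)-3,5-dimethoxyphenyl]-2-methoxy-3-[4-methoxy-3,5-bis(pivaloyloxy)phenyl]propane-1,3-dione
Product: 12 1-(4-hydroxy-3,5-dimethoxyphenyl)-2-methoxy-3-[4-methoxy-3,5-bis(pivaloyloxy)phenyl]propane-1,3-dione
Conditions: H2 (1 atm), 10% Pd/C, EtOAc, rt
Reagents that add atoms: none
Why: hydrogenolysis of the benzyl aryl ether should free only the syringyl phenol, since aryl ketones, pivalates and methyl ethers are inert under these conditions.

Step 7
Reactants: 12 1-(4-hydroxy-3,5-dimethoxyphenyl)-2-methoxy-3-[4-methoxy-3,5-bis(pivaloyloxy)phenyl]propane-1,3-dione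
Product: 15 7-hydroxy-3,6,8-trimethoxy-2-[4-methoxy-3,5-bis(pivaloyloxy)phenyl]-4H-chromen-4-one, via masked o-benzoquinone 13 (not isolated), via 8,8a-dihydrochromenone 14 (not isolated)
Conditions: PhI(OAc)2 (1.05 equiv), MeOH–CH2Cl2, −10 → 0 °C; then PPTS (0.2 equiv), 0 → 40 °C
Reagents that add atoms: methanol, CO (enters as the second methoxy group of the ketal carbon of 13; one of the two ketal methoxy groups is kept as 8-OMe)
Why: Proposed new method: PhI(OAc)2 should oxidise the only free phenol of 12 and methanol should be captured at a methoxy-bearing ortho carbon to give the masked o-benzoquinone 13, a linearly conjugated 2,4-dienone whose δ-carbon (future C8a, also β to the aryl ketone) and β-carbon (future C5) are the two ring carbons meta to the phenol oxygen. The enol oxygen of the 2-methoxy-1,3-diketone should then add to the δ-carbon in a 6-endo-trig oxa-Michael addition (equivalently a 6π-oxa-electrocyclisation of the 1-oxatriene O=C2–C3=C4(OH)–C4a=C8a), which closes ring C through the O1–C8a bond to give 14, and acid-promoted loss of methanol from the C8 ketal through the arenium ion should restore the aromatic ring. The closest known reaction types are the domino Michael addition/aromatisation of masked o-benzoquinones with external S-, N- and C-nucleophiles and the oxa-Michael closure of 2'-hydroxychalcones to flavanones. No stereocentre remains, since C8a of 14 and C2 of 12 both become sp2. O- over C-attack is secured because C-attack would need a four-membered ring, and site selectivity is not needed because the C2-symmetric syringyl ring gives the same flavone from ketalisation at either methoxy carbon and attack at either ortho carbon. Chemoselectivity rests on ring B carrying no free phenol and on consuming one equivalent of oxidant at low temperature before the acid regenerates a phenol.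

Step 8
Reactants: 15 7-hydroxy-3,6,8-trimethoxy-2-[4-methoxy-3,5-bis(pivaloyloxy)phenyl]-4H-chromen-4-one
Product: 18 5,7-dihydroxy-3,6,8-trimethoxy-2-[4-methoxy-3,5-bis(pivaloyloxy)phenyl]-4H-chromen-4-one, via 7-O-trifluoroacetate 16 (not isolated), via 5,7-bis(trifluoroacetate) 17 (not isolated)
Conditions: TFAA/TFA (1:1), rt, 30 min; then [RuCl2(p-cymene)]2 (5 mol%), PhI(OCOCF3)2 (2 equiv), 80 °C; concentrate; THF/sat. aq. NaHCO3, rt
Reagents that add atoms: [bis(trifluoroacetoxy)iodo]benzene, O=C(OI(OC(=O)C(F)(F)F)c1ccccc1)C(F)(F)F (supplies the C5 oxygen as a trifluoroacetate)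
Why: Ru(II)-catalysed, C4-carbonyl-directed C–H oxygenation of flavones at C5 is a known reaction class, and here C5–H is the only C–H on ring A and lies peri to the chromone carbonyl (five-membered ruthenacycle), the phenol is masked as its trifluoroacetate before the oxidant is added, and bicarbonate cleaves the aryl trifluoroacetates but not the pivalates.

Step 9
Reactants: 18 5,7-dihydroxy-3,6,8-trimethoxy-2-[4-methoxy-3,5-bis(pivaloyloxy)phenyl]-4H-chromen-4-one
Product: 19 5,7,3',5'-tetrahydroxy-3,6,8,4'-tetramethoxyflavone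
Conditions: K2CO3 (3 equiv), degassed MeOH, rt, Ar; 1 M HCl to pH 3–4
Reagents that add atoms: none
Why: base-mediated methanolysis (transesterification) of the two aryl pivalates should proceed at room temperature without affecting the methyl ethers or the 3-methoxychromone, and exclusion of air protects the electron-rich polyphenol.

**Compound list**

1 | 4-bromo-2,6-dimethoxyphenol | COc1cc(Br)cc(OC)c1O | starting material
2 | 2-(benzyloxy)-5-bromo-1,3-dimethoxybenzene | COc1cc(Br)cc(OC)c1OCc1ccccc1 | intermediate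
3 | N,2-dimethoxy-N-methylacetamide | COCC(=O)N(C)OC | starting material
4 | [4-(benzyloxy)-3,5-dimethoxyphenyl]lithium | [Li]c1cc(OC)c(OCc2ccccc2)c(OC)c1 | intermediate (not isolated)
5 | lithium 1-[4-(benzyloxy)-3,5-dimethoxyphenyl]-2-methoxy-1-[methoxy(methyl)amino]ethan-1-olate | COCC(O[Li])(N(C)OC)c1cc(OC)c(OCc2ccccc2)c(OC)c1 | intermediate (not isolated)
6 | 1-[4-(benzyloxy)-3,5-dimethoxyphenyl]-2-methoxyethan-1-one | COCC(=O)c1cc(OC)c(OCc2ccccc2)c(OC)c1 | intermediate
7 | 3,5-dihydroxy-4-methoxybenzoic acid | COc1c(O)cc(C(=O)O)cc1O | starting material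
8 | 4-methoxy-3,5-bis(pivaloyloxy)benzoic pivalic anhydride | COc1c(OC(=O)C(C)(C)C)cc(cc1OC(=O)C(C)(C)C)C(=O)OC(=O)C(C)(C)C | intermediate (not isolated)
9 | 4-methoxy-3,5-bis(pivaloyloxy)benzoic acid | COc1c(OC(=O)C(C)(C)C)cc(C(=O)O)cc1OC(=O)C(C)(C)C | intermediate
10 | 4-methoxy-3,5-bis(pivaloyloxy)benzoyl chloride | COc1c(OC(=O)C(C)(C)C)cc(C(Cl)=O)cc1OC(=O)C(C)(C)C | intermediate
11 | 1-[4-(benzyloxy)-3,5-dimethoxyphenyl]-2-methoxy-3-[4-methoxy-3,5-bis(pivaloyloxy)phenyl]propane-1,3-dione (racemic) | COC(C(=O)c1cc(OC)c(OCc2ccccc2)c(OC)c1)C(=O)c1cc(OC(=O)C(C)(C)C)c(OC)c(OC(=O)C(C)(C)C)c1 | intermediate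
12 | 1-(4-hydroxy-3,5-dimethoxyphenyl)-2-methoxy-3-[4-methoxy-3,5-bis(pivaloyloxy)phenyl]propane-1,3-dione (racemic) | COC(C(=O)c1cc(OC)c(O)c(OC)c1)C(=O)c1cc(OC(=O)C(C)(C)C)c(OC)c(OC(=O)C(C)(C)C)c1 | intermediate
13 | 2-methoxy-1-[4-methoxy-3,5-bis(pivaloyloxy)phenyl]-3-(3,3,5-trimethoxy-4-oxocyclohexa-1,5-dien-1-yl)propane-1,3-dione | COC(C(=O)C1=CC(OC)(OC)C(=O)C(OC)=C1)C(=O)c1cc(OC(=O)C(C)(C)C)c(OC)c(OC(=O)C(C)(C)C)c1 | intermediate (not isolated)
14 | 7-hydroxy-3,6,8,8-tetramethoxy-2-[4-methoxy-3,5-bis(pivaloyloxy)phenyl]-8,8a-dihydro-4H-chromen-4-one (racemic) | COC1=C(c2cc(OC(=O)C(C)(C)C)c(OC)c(OC(=O)C(C)(C)C)c2)OC2C(=CC(OC)=C(O)C2(OC)OC)C1=O | intermediate (not isolated)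
15 | 7-hydroxy-3,6,8-trimethoxy-2-[4-methoxy-3,5-bis(pivaloyloxy)phenyl]-4H-chromen-4-one | COc1cc2c(=O)c(OC)c(-c3cc(OC(=O)C(C)(C)C)c(OC)c(OC(=O)C(C)(C)C)c3)oc2c(OC)c1O | intermediate
16 | 3,6,8-trimethoxy-2-[4-methoxy-3,5-bis(pivaloyloxy)phenyl]-4-oxo-4H-chromen-7-yl trifluoroacetate | COc1cc2c(=O)c(OC)c(-c3cc(OC(=O)C(C)(C)C)c(OC)c(OC(=O)C(C)(C)C)c3)oc2c(OC)c1OC(=O)C(F)(F)F | intermediate (not isolated)
17 | 3,6,8-trimethoxy-2-[4-methoxy-3,5-bis(pivaloyloxy)phenyl]-4-oxo-4H-chromene-5,7-diyl bis(trifluoroacetate) | COc1c(OC(=O)C(F)(F)F)c2c(=O)c(OC)c(-c3cc(OC(=O)C(C)(C)C)c(OC)c(OC(=O)C(C)(C)C)c3)oc2c(OC)c1OC(=O)C(F)(F)F | intermediate (not isolated)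
18 | 5,7-dihydroxy-3,6,8-trimethoxy-2-[4-methoxy-3,5-bis(pivaloyloxy)phenyl]-4H-chromen-4-one | COc1c(O)c2c(=O)c(OC)c(-c3cc(OC(=O)C(C)(C)C)c(OC)c(OC(=O)C(C)(C)C)c3)oc2c(OC)c1O | intermediate
19 | 5,7,3',5'-tetrahydroxy-3,6,8,4'-tetramethoxyflavone | COc1c(O)cc(-c2oc3c(OC)c(O)c(OC)c(O)c3c(=O)c2OC)cc1O | target

**Summary**

Total step count: 9. Longest linear sequence: 7 steps (steps 1, 2, 5, 6, 7, 8, 9 from compound 1).

Steps most likely to fail:

1. Step 7 (Proposed new method). The masked o-benzoquinone may be intercepted by methanol or dimerise by Diels–Alder reaction before the tethered enol oxygen closes the ring, or the product phenol may be re-oxidised. Fallback, setting out from 6 and 10 and returning at 15: ketone 6 would be brominated with NBS in MeCN at the ring position ortho to the acyl group to give 1-[4-(benzyloxy)-2-bromo-3,5-dimethoxyphenyl]-2-methoxyethan-1-one F1. C-acylation with 10 under the conditions of step 5 would give 1-[4-(benzyloxy)-2-bromo-3,5-dimethoxyphenyl]-2-methoxy-3-[4-methoxy-3,5-bis(pivaloyloxy)phenyl]propane-1,3-dione F2. Intramolecular Ullmann O-arylation of its enolate (CuI, 1,10-phenanthroline, K3PO4, DMF, 90 °C) would close the pyranone ring to 7-(benzyloxy)-3,6,8-trimethoxy-2-[4-methoxy-3,5-bis(pivaloyloxy)phenyl]-4H-chromen-4-one F3, and hydrogenolysis (H2, Pd/C, EtOAc) would give 15.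

2. Step 8. C–H metalation at C5 may be slow because the position is flanked by the 6-methoxy group, and the iodine(III) oxidant may degrade the electron-rich ring A or functionalise ring B ortho to a pivalate. Fallback, setting out from 15 and returning at 19: electrophilic bromination with NBS (MeCN, 0 °C) at the only free A-ring position would give 5-bromo-7-hydroxy-3,6,8-trimethoxy-2-[4-methoxy-3,5-bis(pivaloyloxy)phenyl]-4H-chromen-4-one F4. Ullmann methoxylation (NaOMe, CuBr, DMF–MeOH, 110 °C), in which methoxide also cleaves both pivalates, would give 2-(3,5-dihydroxy-4-methoxyphenyl)-7-hydroxy-3,5,6,8-tetramethoxy-4H-chromen-4-one F5. Selective demethylation of the 5-methoxy group through the C4-carbonyl chelate (AlCl3, MeCN, rt) would give 19.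

3. Step 5. The magnesium enolate may be O-acylated or the diketone acylated a second time instead of clean C-acylation. Fallback, setting out from 6 and 10 and returning at 11: acid chloride 10 would be reduced with LiAlH(Ot-Bu)3 (THF, −78 °C) to 4-methoxy-3,5-bis(pivaloyloxy)benzaldehyde F6. Aldol addition of the lithium enolate of 6 (LDA, THF, −78 °C) would give 1-[4-(benzyloxy)-3,5-dimethoxyphenyl]-3-hydroxy-2-methoxy-3-[4-methoxy-3,5-bis(pivaloyloxy)phenyl]propan-1-one F7 as a diastereomer mixture, and oxidation with Dess–Martin periodinane (CH2Cl2, rt) would give 11.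

**Further compounds**

F1 | step 7 | 1-[4-(benzyloxy)-2-bromo-3,5-dimethoxyphenyl]-2-methoxyethan-1-one | COCC(=O)c1cc(OC)c(OCc2ccccc2)c(OC)c1Br
F2 | step 7 | 1-[4-(benzyloxy)-2-bromo-3,5-dimethoxyphenyl]-2-methoxy-3-[4-methoxy-3,5-bis(pivaloyloxy)phenyl]propane-1,3-dione | COC(C(=O)c1cc(OC)c(OCc2ccccc2)c(OC)c1Br)C(=O)c1cc(OC(=O)C(C)(C)C)c(OC)c(OC(=O)C(C)(C)C)c1
F3 | step 7 | 7-(benzyloxy)-3,6,8-trimethoxy-2-[4-methoxy-3,5-bis(pivaloyloxy)phenyl]-4H-chromen-4-one | COc1cc2c(=O)c(OC)c(-c3cc(OC(=O)C(C)(C)C)c(OC)c(OC(=O)C(C)(C)C)c3)oc2c(OC)c1OCc1ccccc1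
F4 | step 8 | 5-bromo-7-hydroxy-3,6,8-trimethoxy-2-[4-methoxy-3,5-bis(pivaloyloxy)phenyl]-4H-chromen-4-one | COc1c(Br)c2c(=O)c(OC)c(-c3cc(OC(=O)C(C)(C)C)c(OC)c(OC(=O)C(C)(C)C)c3)oc2c(OC)c1O
F5 | step 8 | 2-(3,5-dihydroxy-4-methoxyphenyl)-7-hydroxy-3,5,6,8-tetramethoxy-4H-chromen-4-one | COc1c(O)cc(-c2oc3c(OC)c(O)c(OC)c(OC)c3c(=O)c2OC)cc1O
F6 | step 5 | 4-methoxy-3,5-bis(pivaloyloxy)benzaldehyde | COc1c(OC(=O)C(C)(C)C)cc(C=O)cc1OC(=O)C(C)(C)C
F7 | step 5 | 1-[4-(benzyloxy)-3,5-dimethoxyphenyl]-3-hydroxy-2-methoxy-3-[4-methoxy-3,5-bis(pivaloyloxy)phenyl]propan-1-one (diastereomer mixture) | COC(C(=O)c1cc(OC)c(OCc2ccccc2)c(OC)c1)C(O)c1cc(OC(=O)C(C)(C)C)c(OC)c(OC(=O)C(C)(C)C)c1
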